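**Retrosynthetic overview**
- Target 5 ⇒ (13R,14R)-13,14-epoxide 4: the exocyclic C13=C16 alkene and the free C14 carbinol come from opening the oxirane at C13, with the C14–O bond kept.
- 4 ⇒ E-allylic alcohol 3: both oxirane C–O bonds (C13, C14) come from a reagent-controlled epoxidation.
- 3 ⇒ isocupressic acid 1: the C8–O bond (8α-OH, 8β-CH3) comes from Markovnikov hydration of the exocyclic 8(17)-alkene.
- Rings: no ring is built. Ring A, ring B and C4, C5, C9, C10 are carried intact from 1; the route consists of C–O bond formations on that skeleton.

Assumption: isocupressic acid (1), a catalogue natural product (the main labdane acid of Pinus ponderosa needles), is taken as the purchasable starting material; all other inputs are bulk reagents.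

Target read from the SMILES: (4S,5R,8R,9R,10S,14S)-8,14,15-trihydroxylabd-13(16)-en-19-oic acid (normal labdane series, axial C19 acid, 8α-OH). The ring stereocentres match those of 1.

**Step 1**
Reactants: 1 isocupressic acid
Product: 3 (13E)-8α,15-dihydroxylabd-13-en-19-oic acid, via 17-acetoxymercurio adduct 2 (not isolated)
Conditions: Hg(OAc)2 (1.0 equiv), THF/H2O 1:1, 0 °C to rt; then 3 M NaOH, NaBH4, 0 °C; then 1 M HCl to pH 3
Reagents that add atoms: water, O; Hg(OAc)2, CC(=O)O[Hg]OC(C)=O (Hg and one acetate stay in 2 only)
Why: Brown oxymercuration–demercuration: the electrophilic divalent mercury salt adds to the 1,1-disubstituted exocyclic alkene much faster than to the trisubstituted, inductively deactivated allylic-alcohol alkene, and water opens the mercurinium ion at tertiary C8 by equatorial attack away from the axial C10 methyl, which sets C8 as 8α-OH with the former CH2 becoming the axial 8β-methyl after NaBH4 cleaves the C–Hg bond.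

**Step 2**
Reactants: 3 (13E)-8α,15-dihydroxylabd-13-en-19-oic acid
Product: 4 (13R,14R)-13,14-epoxy-8α,15-dihydroxylabdan-19-oic acid
Conditions: 1,2:4,5-di-O-isopropylidene-β-D-erythro-2,3-hexodiulo-2,6-pyranose (D-fructose-derived Shi ketone, 30 mol %), KHSO5 (as Oxone, 1.5 equiv), K2CO3, Bu4NHSO4 (cat.), MeCN–CH2(OMe)2/aq. Na2B4O7 buffer (pH 10.5), 0 °C; work-up at pH 5, 0 °C, crude used at once
Reagents that add atoms: potassium peroxymonosulfate KHSO5, [K+].[O-]S(=O)(=O)OO
Why: Shi asymmetric epoxidation: the chiral dioxirane delivers oxygen through its spiro transition state to the alkene face that gives (R,R)-epoxides from E-alkenes and (2R,3R)-glycidols from E-allylic alcohols, which sets C13 and C14 as (13R,14R), while the basic, Lewis-acid-free medium tolerates the carboxylate and keeps the C8 hydroxyl from opening the new oxirane.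

**Step 3**
Reactants: 4 (13R,14R)-13,14-epoxy-8α,15-dihydroxylabdan-19-oic acid
Product: 5 (14S)-8α,14,15-trihydroxylabd-13(16)-en-19-oic acid (CNP0216809.1)
Conditions: Cp2TiCl2 (10 mol %), Co(salen) (C16H14CoN2O2, 5 mol %), Zn dust (30 mol %), 2,4,6-collidine·HCl (1.5 equiv), THF, 25 °C
Reagents that add atoms: none
Why: Proposed new method: bimetallic radical redox-relay isomerization of an epoxide to an allylic alcohol, run here on a kind of substrate where it has not been shown (a free 2,3-epoxy alcohol that also carries a free tertiary hydroxyl and a carboxylic acid); trivalent titanium (Cp2TiCl made from Cp2TiCl2 and Zn), held by the C15 alkoxide and the oxirane oxygen, breaks the C13–O bond homolytically to the tertiary C13 radical so the C14–O bond and its configuration are untouched (14R in 4 becomes 14S in 5 only through the priority change), the divalent cobalt complex takes a hydrogen atom from the least hindered C16 methyl to form the C13=C16 double bond, and the cobalt hydride then protonates the titanium alkoxide and returns the electron so both metals turn over; since no C13 cation forms, the 8α-hydroxyl cannot close the 8,13-ether that Lewis or Brønsted acids would give; closest known reaction type: titanium/cobalt-catalysed radical isomerization of simple epoxides to allylic alcohols and Cp2TiCl-mediated homolytic epoxide opening.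

**Compound list**
1 | isocupressic acid, (4S,5R,9S,10R,13E)-15-hydroxylabda-8(17),13-dien-19-oic acid | OC/C=C(\C)CC[C@@H]1[C@@]2(C)CCC[C@](C)(C(=O)O)[C@@H]2CCC1=C | starting material
2 | (13E)-17-(acetoxymercurio)-8α,15-dihydroxylabd-13-en-19-oic acid (8α-OH, axial 8β-CH2HgOAc) | OC/C=C(\C)CC[C@@H]1[C@@]2(C)CCC[C@](C)(C(=O)O)[C@@H]2CC[C@@]1(C[Hg]OC(C)=O)O | intermediate
3 | (4S,5R,8R,9R,10S,13E)-8α,15-dihydroxylabd-13-en-19-oic acid | OC/C=C(\C)CC[C@@H]1[C@@]2(C)CCC[C@](C)(C(=O)O)[C@@H]2CC[C@@]1(C)O | intermediate
4 | (4S,5R,8R,9R,10S,13R,14R)-13,14-epoxy-8α,15-dihydroxylabdan-19-oic acid | OC[C@H]1O[C@]1(C)CC[C@@H]2[C@@]3(C)CCC[C@](C)(C(=O)O)[C@@H]3CC[C@@]2(C)O | intermediate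
5 | (4S,5R,8R,9R,10S,14S)-8α,14,15-trihydroxylabd-13(16)-en-19-oic acid (CNP0216809.1) | C=C(CC[C@@H]1[C@@]2(C)CCC[C@](C)(C(=O)O)[C@@H]2CC[C@@]1(C)O)[C@H](O)CO | target

**Totals**
Total step count: 3. Longest linear sequence: 3 steps (1 → 3 → 4 → 5).

**Steps most likely to fail and fallbacks**

Step 3 (the proposed new step). Risks: the C13 radical may be reduced to the saturated 14,15-diol, the epoxide may be deoxygenated back to 3, the cobalt hydride may isomerize the product alkene, or hydrogen may be taken from C12 instead of C16. Fallback, known chemistry: it sets out from 4 and uses the lithium amide epoxide-to-allylic-alcohol rearrangement (LiNEt2, 6 equiv, THF/Et2O, 0 °C to rt, acidic work-up at pH 4). This is an alkoxide-assisted syn-β-elimination that removes a proton from the C16 methyl in preference to the C12 methylene and involves no cation, so the 8,13-ether is again avoided. It comes back to the route at 5 and makes no new compound (F0).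

Step 2. Risks: facial selectivity below about 95:5 (the minor epoxide ends as the 14-epimer of 5, separable as a diastereomer), and acid-triggered closure of the 8,13-ether while the hydroxy-epoxy acid 4 is handled. Fallback: it sets out from 3 and switches from dioxirane control to hydroxyl-directed titanium–tartrate control on a protected acid. The carboxylate is O-allylated (allyl bromide, K2CO3, DMF, rt) to allyl (13E)-8α,15-dihydroxylabd-13-en-19-oate F1. Sharpless asymmetric epoxidation (Ti(OiPr)4, diisopropyl D-tartrate, t-BuOOH, 4 Å sieves, CH2Cl2, −20 °C) gives allyl (13R,14R)-13,14-epoxy-8α,15-dihydroxylabdan-19-oate F2; the D-tartrate gives the (2R,3R) sense on E-allylic alcohols. Deallylation with Pd(PPh3)4 (5 mol %) and morpholine in THF at rt comes back to the route at 4.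

Step 1. Risks: mercury-assisted closure of the C8 hydroxyl onto the side-chain alkene if any excess Hg(OAc)2 is present, and incomplete conversion of the hindered exocyclic alkene. Fallback: it sets out from 1 and replaces the ionic addition by a radical one, Mukaiyama hydration (Co(acac)2 cat., PhSiH3, O2, THF/i-PrOH, rt). Metal-hydride hydrogen-atom transfer favours the 1,1-disubstituted alkene, and the tertiary C8 radical is oxygenated from the equatorial α side. It comes back to the route at 3 and makes no new compound (F0).

**Further compounds**
F0 | step 1 | none | none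
F1 | step 2 | allyl (13E)-8α,15-dihydroxylabd-13-en-19-oate | OC/C=C(\C)CC[C@@H]1[C@@]2(C)CCC[C@](C)(C(=O)OCC=C)[C@@H]2CC[C@@]1(C)O
F2 | step 2 | allyl (13R,14R)-13,14-epoxy-8α,15-dihydroxylabdan-19-oate | OC[C@H]1O[C@]1(C)CC[C@@H]2[C@@]3(C)CCC[C@](C)(C(=O)OCC=C)[C@@H]3CC[C@@]2(C)O
F0 | step 3 | none | none
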